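Ring B is not made by substituting a benzene; it is assembled on the ring-A oxygen. Its C1' ester carbon and C2' aryloxy carbon come from an aryloxypropiolate, and C3'–C6' (C4' methoxy, C6' pentanoyl, which sits meta to both ring-B oxygens) come from 4-methoxy-6-pentanoyl-2-pyranone. One thermal cycloaddition with CO2 extrusion forms C2'–C3' and C1'–C6' and delivers the complete tetrasubstituted arene already attached to ring A. The precursor is the ring-A aryl ynol ether methyl ester, with ring A (from olivetol) carrying benzyl ethers at O2/O4 and a tert-butyl ester at C1, chosen to survive the organolithium steps that build it.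

Key step: step 10

Remark: the target has no stereocentre, and its diaryl ether axis carries too few ortho substituents for stable atropisomers, so it is achiral and no enantiocontrol is needed. Ring A is numbered C1 (carboxyl) to C6 (pentyl) and ring B C1' (ester) to C6' (pentanoyl) throughout.

Step 1
Reactants: 1 olivetol (5-pentylbenzene-1,3-diol)
Product: 2 4,6-dibromo-5-pentylbenzene-1,3-diol
Conditions: Br2 (2.05 equiv), CH2Cl2, −15 °C → 0 °C
Reagents that add atoms: bromine, BrBr
Why: Electrophilic aromatic bromination of a resorcinol goes to the two positions ortho to one hydroxyl and para to the other (both flanking the pentyl chain), and two equivalents at low temperature should leave the position between the hydroxyls free.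

Step 2
Reactants: 2 4,6-dibromo-5-pentylbenzene-1,3-diol
Product: 3 1,5-bis(benzyloxy)-2,4-dibromo-3-pentylbenzene
Conditions: BnBr (2.4 equiv), K2CO3, DMF, rt → 50 °C
Reagents that add atoms: benzyl bromide, BrCc1ccccc1
Why: Williamson etherification of the two acidic ortho-bromophenols should proceed cleanly on oxygen with a benzylic halide in a dipolar aprotic solvent.

Step 3
Reactants: 3 1,5-bis(benzyloxy)-2,4-dibromo-3-pentylbenzene
Product: 5 tert-butyl 2,4-bis(benzyloxy)-5-bromo-6-pentylbenzoate, via aryllithium 4 (not isolated)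
Conditions: n-BuLi (1.05 equiv), THF, −78 °C; then Boc2O, −78 °C → rt
Reagents that add atoms: di-tert-butyl dicarbonate, CC(C)(C)OC(=O)OC(=O)OC(C)(C)C; n-butyllithium, [Li]CCCC (supplies only the lithium of 4)
Why: Bromine–lithium exchange of one of the two symmetry-equivalent bromides (the monolithio species resists a second exchange) followed by acylation of the aryllithium with Boc2O should give the di-ortho-substituted tert-butyl ester, which is too hindered to add a second aryllithium.

Step 4
Reactants: 5 tert-butyl 2,4-bis(benzyloxy)-5-bromo-6-pentylbenzoate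
Product: 8 tert-butyl 2,4-bis(benzyloxy)-5-hydroxy-6-pentylbenzoate, via aryllithium 6 (not isolated), via lithium aryltrimethoxyborate 7 (not isolated)
Conditions: n-BuLi (1.1 equiv), THF, −78 °C; B(OMe)3, −78 → 0 °C; then AcOH, 30% H2O2, 0 °C → rt
Reagents that add atoms: hydrogen peroxide, OO; n-butyllithium, [Li]CCCC (lithium of 6 and 7 only); trimethyl borate, COB(OC)OC (boron and methoxy groups of 7 only)
Why: A second bromine–lithium exchange, which the hindered tert-butyl ester tolerates at −78 °C, followed by borylation and oxidative aryl migration from boron to oxygen (boronate oxidation) should place the C5 hydroxyl exactly where the bromine was.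

Step 5
Reactants: 8 tert-butyl 2,4-bis(benzyloxy)-5-hydroxy-6-pentylbenzoate; 9 trichloroethylene
Product: 11 tert-butyl 2,4-bis(benzyloxy)-5-{[(E)-1,2-dichloroethenyl]oxy}-6-pentylbenzoate, via dichloroacetylene 10 (not isolated)
Conditions: K2CO3, DMF, 70 °C
Reagents that add atoms: none
Why: Base-induced dehydrochlorination of trichloroethylene gives dichloroacetylene in solution, to which the phenoxide adds in anti fashion (nucleophilic addition to a haloalkyne, first stage of the Greene ynol ether synthesis), so the C5–O bond is made without any hindered aryl C–O coupling.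

Step 6
Reactants: 11 tert-butyl 2,4-bis(benzyloxy)-5-{[(E)-1,2-dichloroethenyl]oxy}-6-pentylbenzoate; 12 methyl chloroformate
Product: 15 tert-butyl 2,4-bis(benzyloxy)-5-[(3-methoxy-3-oxoprop-1-yn-1-yl)oxy]-6-pentylbenzoate, via chloroethynyl ether 13 (not isolated), via lithium aryloxyacetylide 14 (not isolated)
Conditions: n-BuLi (2.1 equiv), THF, −78 → −40 °C; then ClCO2Me, −78 → 0 °C; cold NaHCO3 work-up
Reagents that add atoms: n-butyllithium, [Li]CCCC (lithium of 14 only)
Why: In the Greene ynol ether synthesis, deprotonation and β-elimination give the chloroalkyne, chlorine–lithium exchange gives the lithium acetylide, and C-acylation with the chloroformate gives the alkynoate; the hindered tert-butyl ester should not be attacked by n-butyllithium at these temperatures.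

Step 7
Reactants: 16 4-methoxy-6-methyl-2H-pyran-2-one
Product: 17 4-methoxy-2-oxo-2H-pyran-6-carbaldehyde
Conditions: SeO2, 1,4-dioxane, 160 °C (sealed tube)
Reagents that add atoms: selenium dioxide, O=[Se]=O
Why: Riley oxidation of the vinylogously activated 6-methyl group should stop at the aldehyde and leave the methoxypyranone ring intact.

Step 8
Reactants: 17 4-methoxy-2-oxo-2H-pyran-6-carbaldehyde
Product: 18 6-(1-hydroxypentyl)-4-methoxy-2H-pyran-2-one (racemic)
Conditions: n-BuMgCl (1.05 equiv), THF, −78 °C; aq NH4Cl
Reagents that add atoms: butylmagnesium chloride, CCCC[Mg]Cl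
Why: Grignard 1,2-addition should take place at the aldehyde, which is far more electrophilic than the vinylogous-carbonate pyranone carbonyl at −78 °C; the carbinol centre is formed racemic and is removed in the next step.

Step 9
Reactants: 18 6-(1-hydroxypentyl)-4-methoxy-2H-pyran-2-one
Product: 19 4-methoxy-6-pentanoyl-2H-pyran-2-one
Conditions: Dess–Martin periodinane, CH2Cl2, rt
Reagents that add atoms: none
Why: Dess–Martin oxidation converts the secondary alcohol into the ketone under near-neutral conditions that the pyranone tolerates.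

Step 10
Reactants: 15 tert-butyl 2,4-bis(benzyloxy)-5-[(3-methoxy-3-oxoprop-1-yn-1-yl)oxy]-6-pentylbenzoate; 19 4-methoxy-6-pentanoyl-2H-pyran-2-one
Product: 21 tert-butyl 2,4-bis(benzyloxy)-5-[5-methoxy-2-(methoxycarbonyl)-3-pentanoylphenoxy]-6-pentylbenzoate, via bridged lactone 20 (not isolated)
Conditions: 19 (2 equiv), toluene (1 M), BHT (cat.), base-washed sealed tube, 150–160 °C
Reagents that add atoms: none
Why: The pyranone diene C3=C4–C5=C6 of 19 and the alkyne of 15 should combine in a thermal, polarity-matched and probably asynchronous [4+2] cycloaddition to the bridged lactone 20, which then loses CO2 by retro-[4+2] under the same conditions, driven by aromatisation. The closest known reaction type is the Diels–Alder/decarboxylation of 4-alkoxy-2-pyranones with acetylenic esters to benzoates and phthalates, together with the additions of ynol ethers and ynamines to acceptor-substituted 2-pyranones. Ring B is closed intermolecularly by the cycloaddition itself, both ring bonds (C2'–C3' and C1'–C6') coming from the one [4+2] event, and the six-membered ring is then unbridged by cycloreversion. No stereocentre survives, since the two bridgehead centres of 20 form as a racemate and become aromatic carbons on CO2 loss. The step needs regioselectivity, and the substrate supplies it from both sides: pyranone C3, the donor terminus β to the C4 methoxy group, bonds to the aryloxy-bearing alkyne carbon (the electrophilic β-carbon of the ynoate), while C6, the acyl-bearing acceptor terminus, bonds to the ester-bearing carbon (the nucleophilic β-carbon of the ynol ether). The hindered tert-butyl ester and the benzyl ethers should be thermally inert under these neutral conditions.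

Step 11
Reactants: 21 tert-butyl 2,4-bis(benzyloxy)-5-[5-methoxy-2-(methoxycarbonyl)-3-pentanoylphenoxy]-6-pentylbenzoate
Product: 22 2,4-bis(benzyloxy)-5-[5-methoxy-2-(methoxycarbonyl)-3-pentanoylphenoxy]-6-pentylbenzoic acid
Conditions: TFA/CH2Cl2 (1:4), 0 °C → rt
Reagents that add atoms: none
Why: Acidolysis of the tert-butyl ester (alkyl–oxygen cleavage with loss of isobutene) should free the ring-A acid, while the methyl ester, aryl benzyl ethers, ketone and diaryl ether are stable to TFA at room temperature.

Step 12
Reactants: 22 2,4-bis(benzyloxy)-5-[5-methoxy-2-(methoxycarbonyl)-3-pentanoylphenoxy]-6-pentylbenzoic acid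
Product: 23 2,4-dihydroxy-5-[5-methoxy-2-(methoxycarbonyl)-3-pentanoylphenoxy]-6-pentylbenzoic acid (target, CNP0262789.0)
Conditions: H2 (1 atm), 10% Pd/C, EtOAc, rt
Reagents that add atoms: none
Why: Catalytic hydrogenolysis cleaves the two benzylic C–O bonds under neutral conditions at atmospheric pressure, under which the hindered aryl ketone, the methyl ester and the diaryl ether should not be reduced.

Compound list
1 | olivetol (5-pentylbenzene-1,3-diol) | CCCCCc1cc(O)cc(O)c1 | starting material
2 | 4,6-dibromo-5-pentylbenzene-1,3-diol | CCCCCc1c(Br)c(O)cc(O)c1Br | intermediate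
3 | 1,5-bis(benzyloxy)-2,4-dibromo-3-pentylbenzene | CCCCCc1c(Br)c(OCc2ccccc2)cc(OCc2ccccc2)c1Br | intermediate
4 | [2,4-bis(benzyloxy)-5-bromo-6-pentylphenyl]lithium | CCCCCc1c(Br)c(OCc2ccccc2)cc(OCc2ccccc2)c1[Li] | intermediate (not isolated)
5 | tert-butyl 2,4-bis(benzyloxy)-5-bromo-6-pentylbenzoate | CCCCCc1c(Br)c(OCc2ccccc2)cc(OCc2ccccc2)c1C(=O)OC(C)(C)C | intermediate
6 | tert-butyl 2,4-bis(benzyloxy)-5-lithio-6-pentylbenzoate | CCCCCc1c([Li])c(OCc2ccccc2)cc(OCc2ccccc2)c1C(=O)OC(C)(C)C | intermediate (not isolated)
7 | lithium trimethoxyborate of ring A (boron at C5, ester at C1) | [Li+].CO[B-](OC)(OC)c1c(CCCCC)c(C(=O)OC(C)(C)C)c(OCc2ccccc2)cc1OCc1ccccc1 | intermediate (not isolated)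
8 | tert-butyl 2,4-bis(benzyloxy)-5-hydroxy-6-pentylbenzoate | CCCCCc1c(O)c(OCc2ccccc2)cc(OCc2ccccc2)c1C(=O)OC(C)(C)C | intermediate
9 | trichloroethylene | ClC=C(Cl)Cl | starting material
10 | dichloroacetylene | ClC#CCl | intermediate (not isolated)
11 | tert-butyl 2,4-bis(benzyloxy)-5-{[(E)-1,2-dichloroethenyl]oxy}-6-pentylbenzoate | CCCCCc1c(O/C(Cl)=C\Cl)c(OCc2ccccc2)cc(OCc2ccccc2)c1C(=O)OC(C)(C)C | intermediate
12 | methyl chloroformate | COC(=O)Cl | starting material
13 | tert-butyl 2,4-bis(benzyloxy)-5-[(chloroethynyl)oxy]-6-pentylbenzoate | CCCCCc1c(OC#CCl)c(OCc2ccccc2)cc(OCc2ccccc2)c1C(=O)OC(C)(C)C | intermediate (not isolated)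
14 | lithium acetylide of the ring-A aryl ethynyl ether | CCCCCc1c(OC#C[Li])c(OCc2ccccc2)cc(OCc2ccccc2)c1C(=O)OC(C)(C)C | intermediate (not isolated)
15 | tert-butyl 2,4-bis(benzyloxy)-5-[(3-methoxy-3-oxoprop-1-yn-1-yl)oxy]-6-pentylbenzoate | CCCCCc1c(OC#CC(=O)OC)c(OCc2ccccc2)cc(OCc2ccccc2)c1C(=O)OC(C)(C)C | intermediate (key-step precursor)
16 | 4-methoxy-6-methyl-2H-pyran-2-one | Cc1cc(OC)cc(=O)o1 | starting material
17 | 4-methoxy-2-oxo-2H-pyran-6-carbaldehyde | O=Cc1cc(OC)cc(=O)o1 | intermediate
18 | 6-(1-hydroxypentyl)-4-methoxy-2H-pyran-2-one (racemic) | CCCCC(O)c1cc(OC)cc(=O)o1 | intermediate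
19 | 4-methoxy-6-pentanoyl-2H-pyran-2-one | CCCCC(=O)c1cc(OC)cc(=O)o1 | intermediate (key-step precursor)
20 | methyl 8-(ring-A aryloxy)-5-methoxy-3-oxo-1-pentanoyl-2-oxabicyclo[2.2.2]octa-5,7-diene-7-carboxylate (racemic; aryloxy = 4,6-bis(benzyloxy)-3-(tert-butoxycarbonyl)-2-pentylphenoxy) | O=C1OC2(C(=O)CCCC)C=C(OC)C1C(Oc3c(CCCCC)c(C(=O)OC(C)(C)C)c(OCc4ccccc4)cc3OCc3ccccc3)=C2C(=O)OC | intermediate (not isolated)
21 | tert-butyl 2,4-bis(benzyloxy)-5-[5-methoxy-2-(methoxycarbonyl)-3-pentanoylphenoxy]-6-pentylbenzoate | CCCCCc1c(Oc2cc(OC)cc(C(=O)CCCC)c2C(=O)OC)c(OCc2ccccc2)cc(OCc2ccccc2)c1C(=O)OC(C)(C)C | intermediate (key-step product)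
22 | 2,4-bis(benzyloxy)-5-[5-methoxy-2-(methoxycarbonyl)-3-pentanoylphenoxy]-6-pentylbenzoic acid | CCCCCc1c(Oc2cc(OC)cc(C(=O)CCCC)c2C(=O)OC)c(OCc2ccccc2)cc(OCc2ccccc2)c1C(=O)O | intermediate
23 | 2,4-dihydroxy-5-[5-methoxy-2-(methoxycarbonyl)-3-pentanoylphenoxy]-6-pentylbenzoic acid | CCCCCc1c(Oc2cc(OC)cc(C(=O)CCCC)c2C(=O)OC)c(O)cc(O)c1C(=O)O | target

Total step count: 12. Longest linear sequence: 9 steps (steps 1–6, 10, 11, 12, from olivetol); the pyranone branch is steps 7–9.

Steps most likely to fail

1. Step 10. The hindered push–pull alkyne may cycloadd too slowly, so that thermal degradation of the ynol ether (oligomerisation, hydration by adventitious water) or loss of isobutene from the tert-butyl ester outruns ring formation. The fallback separates ring-B construction from ether formation and sets out from pyranone 19 and phenol 8. Heating 19 with methyl 3-bromopropiolate, a conventional electron-poor dienophile with the same polarity sense, should give the bromo bridged lactone methyl 8-bromo-5-methoxy-3-oxo-1-pentanoyl-2-oxabicyclo[2.2.2]octa-5,7-diene-7-carboxylate F1, which loses CO2 to give methyl 2-bromo-4-methoxy-6-pentanoylbenzoate F2. Copper-catalysed Ullmann diaryl ether coupling of F2 with 8 (CuI, picolinic acid, K3PO4, DMSO, 90 °C), assisted by the ortho ester, comes back to the route at 21.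

2. Step 6. Chlorine–lithium exchange may be incomplete, n-butyllithium may deprotonate benzylic positions, and the push–pull alkyne may be hydrated during work-up or chromatography. The fallback brings in the three-carbon ester unit intact and sets out from phenol 8, bypassing steps 5 and 6. Addition–elimination of the phenoxide on methyl 3,3-dichloroacrylate (K2CO3, DMF, rt) should give the chloro enol ether tert-butyl 2,4-bis(benzyloxy)-5-[(1-chloro-3-methoxy-3-oxoprop-1-en-1-yl)oxy]-6-pentylbenzoate F3. Dehydrochlorination with LiHMDS (THF, −78 °C), the classical halo enol ether to ynol ether elimination, comes back to the route at 15.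

3. Step 8. Chemoselectivity may be lost through conjugate addition of the Grignard reagent to the pyranone or through ring opening. The fallback avoids any carbon nucleophile on a formylpyranone and sets out from 16. Deprotonation of the 6-methyl group (LDA, THF, −78 °C) gives 6-(lithiomethyl)-4-methoxy-2H-pyran-2-one F4, which is alkylated with 1-iodobutane to 4-methoxy-6-pentyl-2H-pyran-2-one F5. Selenium dioxide oxidation of the ring-adjacent methylene (dioxane, 140–160 °C), with any alcohol 18 carried on under the conditions of step 9, comes back to the route at 19.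

Further compounds
F1 | step 10 | methyl 8-bromo-5-methoxy-3-oxo-1-pentanoyl-2-oxabicyclo[2.2.2]octa-5,7-diene-7-carboxylate (racemic) | O=C1OC2(C(=O)CCCC)C=C(OC)C1C(Br)=C2C(=O)OC
F2 | step 10 | methyl 2-bromo-4-methoxy-6-pentanoylbenzoate | CCCCC(=O)c1cc(OC)cc(Br)c1C(=O)OC
F3 | step 6 | tert-butyl 2,4-bis(benzyloxy)-5-[(1-chloro-3-methoxy-3-oxoprop-1-en-1-yl)oxy]-6-pentylbenzoate (alkene geometry not defined) | CCCCCc1c(OC(Cl)=CC(=O)OC)c(OCc2ccccc2)cc(OCc2ccccc2)c1C(=O)OC(C)(C)C
F4 | step 8 | 6-(lithiomethyl)-4-methoxy-2H-pyran-2-one | [Li]Cc1cc(OC)cc(=O)o1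
F5 | step 8 | 4-methoxy-6-pentyl-2H-pyran-2-one | CCCCCc1cc(OC)cc(=O)o1
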